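Tuesday's run ends with 15.9% of its starting complex unreacted, and Saturday's with 15.9%, though Saturday's scavenger charge is 2.45 times Tuesday's.

| flask | starting complex | incoming ligand | leaving ligand | scavenger | remark | time |
|---|---|---|---|---|---|---|
| Tuesday's | 0.10 M | 0.20 M | 0.50 M | 0.033 M | run made earlier |  |
| Saturday's | 0.10 M | 0.20 M | 0.50 M | 0.081 M | run made earlier |  |
| maple | 0.10 M | 0.200 M | 0.500 M | 0.0500 M |  | 20 h |
| ash | 0.10 M | 0.200 M | 0.500 M | 0.110 M |  | 20 h |
| oak | 0.10 M | 0.200 M | 0.500 M | 0.0750 M |  | 20 h |

| run | time / h | starting complex / % | complex with three exchanged / % |
|---|---|---|---|
| Tuesday's | 2.00 | 20.4 | 49.0 |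
| Tuesday's | 4.00 | 18.4 | 52.7 |
| Tuesday's | 6.00 | 17.5 | 50.1 |
| Tuesday's | 8.00 | 18.3 | 50.0 |
| Tuesday's | 10.0 | 16.3 | 51.5 |
| Tuesday's | 12.0 | 16.8 | 52.4 |
| Tuesday's | 15.0 | 15.9 | 51.1 |
| Saturday's | 1.00 | 24.0 | 41.4 |
| Saturday's | 1.50 | 23.0 | 45.5 |
| Saturday's | 2.50 | 21.8 | 49.2 |
| Saturday's | 4.00 | 19.5 | 49.2 |
| Saturday's | 6.00 | 18.4 | 50.4 |
| Saturday's | 10.0 | 18.2 | 52.8 |
| Saturday's | 15.0 | 15.9 | 51.6 |

(standard deviation of a reading: 1 percentage point)

- percentages count the starting complex that a species holds: one side product counts as two
- leaving ligand is meant together with its idle adduct
- steps thought possible: starting complex + incoming ligand -> leaving ligand + complex with one exchanged; complex with one exchanged + incoming ligand -> leaving ligand + complex with two exchanged; complex with two exchanged + incoming ligand -> leaving ligand + complex with three exchanged; leaving ligand + incoming ligand <-> idle adduct; scavenger + leaving ligand -> scavenged by-product; starting complex + complex with two exchanged -> side product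

- part of the starting complex that has reacted at the end, maple
- part of the starting complex that has reacted at the end, ash
- part of the starting complex that has reacted at the end, oak
- what raising the concentration of scavenger from its lowest to its highest value here does to the part of the starting complex that has reacted (changes below 5 percentage points count as none) (it rises / no change / it falls)

To see why any starting complex is left, we count turnovers with one quantity, the exchange budget B, the incoming ligand charged per starting complex charged, since each exchange costs one incoming ligand. In all these flasks B = 2.00.

Take the first exchange by itself. Each starting complex costs 1, B covers that, and we should expect 100 reacted. Now add the second and third exchanges. A complex taken to the end costs 3, so B pays for 66.7% of the complexes at most, and incoming ligand becomes the limiting reagent.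

Tuesday's last reading bears this out. Its 51.1% of three-exchanged complex has cost 1.53 exchanges, which leaves 0.467. The remaining 33.0% of the complex, at one or two exchanges apiece, would cost 0.330 to 0.660, a span that contains what is left, so we take the budget as used up.

Next comes the side step, in which starting complex meets two-exchanged complex. It costs no incoming ligand, so starting complex can go on falling, and in Tuesday's run it fell from 20.4% at 2.00 h to 15.9% at 15.0 h. Continuing at that pace to 20 h leaves 14.2%, so our figure is 85.8% reacted.

Last come the scavenger, which takes leaving ligand, and the idle adduct, which holds incoming ligand reversibly. Neither alters B, and the last readings of starting complex in the two runs are the same, each good to 1 percentage point. We therefore give maple, ash and oak the same figure, although ash's charge lies beyond Saturday's.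

The forecast, holding that “Incoming ligand looks like the limiter”, gave 84.5%, 85% and 84.8%, slightly below ours, and no change. The flasks give 85.5%, 85.5% and 85.5%: no change, a change of −0.0071 points.

    starting complex + incoming ligand → leaving ligand + complex with one exchanged (k = 0.00574 /M/s)
    complex with one exchanged + incoming ligand → leaving ligand + complex with two exchanged (k = 0.0164 /M/s)
    complex with two exchanged + incoming ligand → leaving ligand + complex with three exchanged (k = 0.0124 /M/s)
    leaving ligand + incoming ligand ⇌ idle adduct, settled at all times (K = 0.600 /M)
    scavenger + leaving ligand → scavenged by-product (k = 0.0129 /M/s)
    starting complex + complex with two exchanged → side product (k = 3.02 × 10⁻⁴ /M/s)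

In ash, half the first exchange's turnover is done by 0.184 h, while in maple the side step, reckoned with starting complex as charged, gives the two-exchanged complex a half-life of 6.4 h; with the starting complex actually left, maple's two-exchanged complex goes from 14.7% at 10.0 h to 12.4% at 20.0 h. At 20.0 h ash holds 0% of its incoming ligand, and its complexes, with side product counted at one exchange per starting complex it holds, carry 2.00 exchanges against B. A neighbour of ash with 0.50 M of incoming ligand has B = 5.00, which should pay for full exchange and spare 40.0% of its ligand. Computed, it reaches 100% reacted, with 29% of its ligand free and 0.0553 M as idle adduct.

(The numbers in the tables were generated by integration with constants of no real substance.)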